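1. At 12 min I read each flask for one thing: D divided by D plus Q.

| flask | L | temperature | remark | time |
|---|---|---|---|---|
| grey | 1.1 M | −10 °C | run made earlier |  |
| amber | 1.8 M | 30 °C | run made earlier |  |
| midnight | 0.80 M | 65 °C |  | 12 min |
| spring | 0.80 M | −5 °C |  | 12 min |
| dawn | 0.80 M | 10 °C |  | 12 min |
| dusk | 0.80 M | 25 °C |  | 12 min |
| winter | 0.80 M | 55 °C |  | 12 min |

| run | time / min | D / % | Q / % |
|---|---|---|---|
| grey | 4.00 | 0 | 0.2 |
| grey | 12.0 | 0 | 0 |
| grey | 15.0 | 0 | 1.1 |
| grey | 30.0 | 1.2 | 0.4 |
| grey | 50.0 | 1.5 | 1.7 |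
| grey | 60.0 | 4.0 | 0.8 |
| amber | 0.833 | 6.5 | 10.2 |
| amber | 1.33 | 7.7 | 22.1 |
| amber | 2.00 | 11.3 | 38.2 |
| amber | 4.00 | 7.2 | 69.4 |
| amber | 6.00 | 5.9 | 81.3 |
| amber | 10.0 | 0.9 | 89.7 |

(each reading ± 1 percentage point)

- the flasks put in order of share of D in all that became D or Q, best first, at 12 min (midnight / spring / dawn / dusk / winter)
- the share of D in all that became D or Q of the flask you put first, at 12 min
- the share of D in all that became D or Q of the flask you put last, at 12 min

2. L gives J, and J gives D and Q, each by its own first-order step. The rate of D over the rate of Q is therefore kD·J / (kQ·J) = kD/kQ. J cancels and time drops out, as long as hardly anything returns from D or Q.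

3. I assume the grey run is near such a case: at 60.0 min it reads D plus Q of 4.80%. Its single readings are too small to give a ratio each, so I sum them, which gives D 6.70% and Q 4.20%.

4. The branch share, D summed over D and Q summed, taken as if nothing returned (selectivity under kinetic control), is 61.5%. It is a loose reading, since each point carries 1 percentage point.

5. The amber run shows where the cancellation fails: D reads 11.3% at 2.00 min but 0.9% at 10.0 min, so D is being lost there.

6. Spring, at −5 °C, lies close to grey at −10 °C and is read earlier than grey's last point. I put spring first, at 61.5%.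

7. The forecast gives spring > dawn > dusk > midnight > winter, with 58% first and 1% last, a top below mine. It calls the hot flasks “fully equilibrated at about 1–2%”.

8. The flasks give spring > dawn > midnight > winter > dusk, with 69.5% first and 3.50% last.

    L → J (k = 0.00710 s⁻¹, Ea = 93.0 kJ mol⁻¹)
    J ⇌ D (K = 0.340, k = 0.0138 s⁻¹, Ea = 84.0 kJ mol⁻¹, ΔH = −14.0 kJ mol⁻¹)
    J ⇌ Q (K = 21.0, k = 0.00676 s⁻¹, Ea = 89.0 kJ mol⁻¹, ΔH = −90.0 kJ mol⁻¹)
    (constants at 25 °C)

In spring L still stood at 92.6% at 12.0 min, with 0.679% D and 0.298% Q formed from J, a share 8 points above my 61.5%. In midnight L was down to 0% by 6.00 min, and D 11.9% and Q 19.6% stood unchanged from then to 120 min, for a share of 37.8%, ahead of winter at 21.1% and dusk at 3.50%. A repeat of dusk at 0 °C keeps 84.8% of its L, holds 2.26% D against 1.19% Q, and shows a share of 65.5%, 4 points from my 61.5%.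

(Readings and results are calculated with made-up constants, and the scatter is random.)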